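**Plan**

- The target is an achiral benzophenone. Ring A (2-ethyl-4,6-dihydroxyphenyl) and ring B are joined through the ketone; ring B carries OH, the ketone carbon and a CH2 group on three neighbouring carbons, and that CH2 holds ring C, a 4-hydroxy-2-pyranone.
- Retrosynthetic cuts, in order: the three O–CH3 bonds; ring C at its lactone O–C(=O) bond and at the bond between the arylacetyl carbonyl and the next CH2; then, in one stroke, the ring B–C(=O) and ring B–CH2 bonds; last the ring A–C(=O) bond.
- The O / C(=O) / CH2 triad on adjacent carbons of ring B is the imprint of 3-methoxybenzyne entering the C(=O)–CH2 bond of a ring A β-ketoester; this feature makes the key step possible.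
- Forward: Friedel–Crafts acylation builds the ring A ketoester, aryne insertion brings in ring B (two C–C bonds, no lasting ring closure), the acetate arm is extended with a dioxinone, thermolysis closes ring C, and BBr3 frees the phenols.
- Stereochemistry: none to set; the target has no stereocentre and no stereogenic double bond.

Key step: step 2

Remark: the target is handled as its 4-hydroxy-2-pyranone tautomer, and 5-ethylresorcinol dimethyl ether, methyl malonyl chloride, the methoxy-substituted silylaryl triflate and the diketene–acetone adduct are taken as catalogue chemicals.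

**Route**

Step 1
Reactants: 1 1-ethyl-3,5-dimethoxybenzene; 2 methyl 3-chloro-3-oxopropanoate (methyl malonyl chloride)
Product: 3 methyl 3-(2-ethyl-4,6-dimethoxyphenyl)-3-oxopropanoate
Conditions: AlCl3 (1.2 equiv), CH2Cl2, 0 °C; cold dilute HCl work-up
Reagents that add atoms: none
Why: Friedel–Crafts acylation of an electron-rich arene: the carbon between ethyl and methoxy is para to the second methoxy group and less crowded than the carbon between the two methoxy groups, the acyl group deactivates the ring against a second acylation, and holding 0 °C limits chelation-assisted loss of the ortho methyl ether.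

Step 2
Reactants: 3 methyl 3-(2-ethyl-4,6-dimethoxyphenyl)-3-oxopropanoate; 4 3-methoxy-2-(trimethylsilyl)phenyl trifluoromethanesulfonate
Product: 7 methyl 2-[2-(2-ethyl-4,6-dimethoxybenzoyl)-3-methoxyphenyl]acetate, via 3-methoxybenzyne 5 (not isolated), via cesium benzocyclobutenoxide 6 (not isolated)
Conditions: 4 (1.5 equiv), CsF (3 equiv), dry MeCN, 80 °C
Reagents that add atoms: none
Why: CsF removes the silyl group of 4 and triflate departs, giving 3-methoxybenzyne 5, while fluoride also generates the enolate of 3; the enolate carbon adds to the aryne carbon remote from methoxy, the aryl anion so formed next to methoxy closes 4-exo-trig onto the ketone to give benzocyclobutenoxide 6, and 6 opens by retro-aldol cleavage of the former C(=O)–CH2 bond to the ester-stabilised benzylic anion, which is protonated to 7. The closest known reaction type is the fluoride-induced acyl-alkylation of arynes by β-ketoesters (formal insertion of an aryne into a carbon–carbon sigma bond), applied here to an aryl ketoester. No ring survives the step, the transient four-membered ring being the only closure, and no stereocentre is left (the two of 6 disappear on ring opening). The selectivity needed is the direction of addition to the unsymmetrical aryne; it is secured by the methoxy group, whose inductive pull and distortion of the triple bond steer the nucleophile to the far carbon, so that the acyl group lands beside oxygen and the acetate arm one carbon on. The likely leak is protonation of the aryl anion before it closes on a ketone flanked by ethyl and methoxy (arylation without acyl transfer); dry MeCN, excess aryne precursor and 80 °C should hold it back, and the twist of the ketone out of the ring A plane keeps its carbonyl electrophilic.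

Step 3
Reactants: 7 methyl 2-[2-(2-ethyl-4,6-dimethoxybenzoyl)-3-methoxyphenyl]acetate
Product: 8 2-[2-(2-ethyl-4,6-dimethoxybenzoyl)-3-methoxyphenyl]acetic acid
Conditions: LiOH·H2O, THF/MeOH/H2O, rt; then 1 M HCl to pH 2
Reagents that add atoms: lithium hydroxide, [Li+].[OH-]
Why: Saponification of an unhindered methyl arylacetate; the diaryl ketone cannot enolise and is screened by four ortho substituents, and aryl methyl ethers are inert to hydroxide.

Step 4
Reactants: 8 2-[2-(2-ethyl-4,6-dimethoxybenzoyl)-3-methoxyphenyl]acetic acid; 9 2,2,6-trimethyl-4H-1,3-dioxin-4-one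
Product: 12 6-{3-[2-(2-ethyl-4,6-dimethoxybenzoyl)-3-methoxyphenyl]-2-oxopropyl}-2,2-dimethyl-4H-1,3-dioxin-4-one, via acyl imidazole 10 (not isolated), via lithium dienolate 11 (not isolated)
Conditions: 8, CDI (1.05 equiv), THF, rt; then added to 9 + LiN(SiMe3)2 (3.5 equiv each), THF, −78 °C; aq. NH4Cl
Reagents that add atoms: none
Why: Crossed Claisen C-acylation of the terminal carbon of a dioxinone dienolate by an acyl imidazole is a known entry to 6-(2-oxoalkyl)dioxinones; the excess dienolate should cover the imidazole N–H released by CDI, the acidic product and the benzylic CH2, inverse addition at −78 °C favours addition over enolisation, and the shielded diaryl ketone stays out of play.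

Step 5
Reactants: 12 6-{3-[2-(2-ethyl-4,6-dimethoxybenzoyl)-3-methoxyphenyl]-2-oxopropyl}-2,2-dimethyl-4H-1,3-dioxin-4-one
Product: 14 6-{[2-(2-ethyl-4,6-dimethoxybenzoyl)-3-methoxyphenyl]methyl}-4-hydroxy-2H-pyran-2-one, via acylketene 13 (not isolated)
Conditions: toluene (0.01 M), 110 °C
Reagents that add atoms: none
Why: Thermal retro-Diels–Alder loss of acetone from the dioxinone gives acylketene 13, which is trapped by the enol oxygen of the neighbouring ketone in a six-membered lactonisation, the established base-free route from 6-(2-oxoalkyl)dioxinones to 6-substituted 4-hydroxy-2-pyranones.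

Step 6
Reactants: 14 6-{[2-(2-ethyl-4,6-dimethoxybenzoyl)-3-methoxyphenyl]methyl}-4-hydroxy-2H-pyran-2-one
Product: 15 6-{[2-(2-ethyl-4,6-dihydroxybenzoyl)-3-hydroxyphenyl]methyl}-4-hydroxy-2H-pyran-2-one
Conditions: BBr3 (8 equiv), CH2Cl2, −78 °C to rt; ice/H2O quench
Reagents that add atoms: none
Why: BBr3 cleavage of aryl methyl ethers: the two ethers ortho to the ketone should fall first through chelation and the para one at room temperature, while the pyranone, a vinylogous acid, is only held as a borate and returned on aqueous quench.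

**Compound list**

1 | 1-ethyl-3,5-dimethoxybenzene | CCc1cc(OC)cc(OC)c1 | starting material
2 | methyl 3-chloro-3-oxopropanoate (methyl malonyl chloride) | COC(=O)CC(=O)Cl | starting material
3 | methyl 3-(2-ethyl-4,6-dimethoxyphenyl)-3-oxopropanoate | CCc1cc(OC)cc(OC)c1C(=O)CC(=O)OC | intermediate
4 | 3-methoxy-2-(trimethylsilyl)phenyl trifluoromethanesulfonate | COc1cccc(OS(=O)(=O)C(F)(F)F)c1[Si](C)(C)C | starting material
5 | 3-methoxybenzyne (1,2-didehydro-3-methoxybenzene) | COC1=CC=CC#C1 | intermediate (not isolated)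
6 | cesium salt of methyl 8-(2-ethyl-4,6-dimethoxyphenyl)-2-methoxy-8-oxidobicyclo[4.2.0]octa-1,3,5-triene-7-carboxylate (racemic, either relative configuration; both centres vanish on ring opening) | CCc1cc(OC)cc(OC)c1C1([O-])C(C(=O)OC)c2cccc(OC)c12.[Cs+] | intermediate (not isolated)
7 | methyl 2-[2-(2-ethyl-4,6-dimethoxybenzoyl)-3-methoxyphenyl]acetate | CCc1cc(OC)cc(OC)c1C(=O)c1c(OC)cccc1CC(=O)OC | intermediate
8 | 2-[2-(2-ethyl-4,6-dimethoxybenzoyl)-3-methoxyphenyl]acetic acid | CCc1cc(OC)cc(OC)c1C(=O)c1c(OC)cccc1CC(=O)O | intermediate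
9 | 2,2,6-trimethyl-4H-1,3-dioxin-4-one | CC1=CC(=O)OC(C)(C)O1 | starting material
10 | 2-[2-(2-ethyl-4,6-dimethoxybenzoyl)-3-methoxyphenyl]-1-(1H-imidazol-1-yl)ethan-1-one | CCc1cc(OC)cc(OC)c1C(=O)c1c(OC)cccc1CC(=O)n1ccnc1 | intermediate (not isolated)
11 | lithium 2,2-dimethyl-6-methylidene-6H-1,3-dioxin-4-olate | [Li+].[O-]C1=CC(=C)OC(C)(C)O1 | intermediate (not isolated)
12 | 6-{3-[2-(2-ethyl-4,6-dimethoxybenzoyl)-3-methoxyphenyl]-2-oxopropyl}-2,2-dimethyl-4H-1,3-dioxin-4-one | CCc1cc(OC)cc(OC)c1C(=O)c1c(OC)cccc1CC(=O)CC1=CC(=O)OC(C)(C)O1 | intermediate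
13 | 6-[2-(2-ethyl-4,6-dimethoxybenzoyl)-3-methoxyphenyl]hex-1-ene-1,3,5-trione | CCc1cc(OC)cc(OC)c1C(=O)c1c(OC)cccc1CC(=O)CC(=O)C=C=O | intermediate (not isolated)
14 | 6-{[2-(2-ethyl-4,6-dimethoxybenzoyl)-3-methoxyphenyl]methyl}-4-hydroxy-2H-pyran-2-one | CCc1cc(OC)cc(OC)c1C(=O)c1c(OC)cccc1Cc1cc(O)cc(=O)o1 | intermediate
15 | 6-{[2-(2-ethyl-4,6-dihydroxybenzoyl)-3-hydroxyphenyl]methyl}-4-hydroxy-2H-pyran-2-one (CNP0234555.0) | CCc1cc(O)cc(O)c1C(=O)c1c(O)cccc1Cc1cc(O)cc(=O)o1 | target

**Totals and risks**

Total step count: 6. Longest linear sequence: 6 steps (1 to 15).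

Risk 1, step 2. The aryl anion may be protonated before it can close on the ketone crowded by ethyl and methoxy, so that arylation occurs without acyl transfer; aryne self-reaction may also outrun enolate capture. The fallback sets out from 1 and comes back at 8, building the same diaryl ketone by cleavage of an indene. NBS in MeCN at 0 °C should brominate 1 para to methoxy and ortho to ethyl, giving 2-bromo-1-ethyl-3,5-dimethoxybenzene F1. Bromine–lithium exchange (n-BuLi, THF, −78 °C), transmetalation with anhydrous CeCl3 and addition to purchased 7-methoxyindan-1-one (COc1cccc2CCC(=O)c12) should give racemic 1-(2-ethyl-4,6-dimethoxyphenyl)-7-methoxy-2,3-dihydro-1H-inden-1-ol F2. Dehydration with p-TsOH in warm toluene should give 3-(2-ethyl-4,6-dimethoxyphenyl)-4-methoxy-1H-indene F3. Lemieux–Johnson cleavage of the ring double bond (OsO4 cat., NaIO4, 2,6-lutidine, dioxane/H2O) should give 2-[2-(2-ethyl-4,6-dimethoxybenzoyl)-3-methoxyphenyl]acetaldehyde F4. Pinnick oxidation (NaClO2, NaH2PO4, 2-methyl-2-butene, t-BuOH/H2O) then returns acid 8.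

Risk 2, step 4. The dienolate may deprotonate the benzylic CH2 of the acyl imidazole (enolisation, ketene formation, return of acid on work-up) instead of attacking its carbonyl. The fallback sets out from 7 and comes back at 12; it replaces the basic acylation by a Lewis-acid aldol addition followed by oxidation. Reduction of 7 with i-Bu2AlH in CH2Cl2 at −78 °C (the diaryl ketone is screened by its four ortho substituents) should give 2-[2-(2-ethyl-4,6-dimethoxybenzoyl)-3-methoxyphenyl]acetaldehyde F5, the same structure as F4. Dioxinone 9 is converted with LiN(SiMe3)2 and Me3SiCl in THF at −78 °C into [(2,2-dimethyl-6-methylidene-6H-1,3-dioxin-4-yl)oxy]trimethylsilane F6. Vinylogous Mukaiyama aldol addition of F6 to F5 (BF3·OEt2, CH2Cl2, −78 °C) should give racemic 6-{3-[2-(2-ethyl-4,6-dimethoxybenzoyl)-3-methoxyphenyl]-2-hydroxypropyl}-2,2-dimethyl-4H-1,3-dioxin-4-one F7. Dess–Martin periodinane in CH2Cl2 then oxidises the secondary alcohol to 12.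

Risk 3, step 6. Cleavage of the methyl ether para to the ketone may stay incomplete, or long exposure of the pyranone-bearing polyphenol to the strong Lewis acid may cause condensation and degradation. The fallback sets out from 8 and comes back at 15; the methyl ethers are removed before ring C exists and the phenols are carried as benzyl ethers, which are removed at the end under neutral conditions.
- BBr3 in CH2Cl2 on 8 should give 2-[2-(2-ethyl-4,6-dihydroxybenzoyl)-3-hydroxyphenyl]acetic acid F8.
- BnBr and K2CO3 in DMF at 60 °C should give benzyl 2-{2-[2,4-bis(benzyloxy)-6-ethylbenzoyl]-3-(benzyloxy)phenyl}acetate F9.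
- LiOH in THF/H2O should give 2-{2-[2,4-bis(benzyloxy)-6-ethylbenzoyl]-3-(benzyloxy)phenyl}acetic acid F10.
- CDI should give 2-{2-[2,4-bis(benzyloxy)-6-ethylbenzoyl]-3-(benzyloxy)phenyl}-1-(1H-imidazol-1-yl)ethan-1-one F11, which is added to dienolate 11 as in step 4 to give 6-(3-{2-[2,4-bis(benzyloxy)-6-ethylbenzoyl]-3-(benzyloxy)phenyl}-2-oxopropyl)-2,2-dimethyl-4H-1,3-dioxin-4-one F12.
- Thermolysis in toluene at 110 °C should pass through 6-{2-[2,4-bis(benzyloxy)-6-ethylbenzoyl]-3-(benzyloxy)phenyl}hex-1-ene-1,3,5-trione F13 to 6-({2-[2,4-bis(benzyloxy)-6-ethylbenzoyl]-3-(benzyloxy)phenyl}methyl)-4-hydroxy-2H-pyran-2-one F14.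
- Hydrogenolysis (H2, 1 atm, Pd/C, EtOAc, rt, stopped once debenzylation is complete) should give 15.

**Further compounds**

F1 | step 2 | 2-bromo-1-ethyl-3,5-dimethoxybenzene | CCc1cc(OC)cc(OC)c1Br
F2 | step 2 | 1-(2-ethyl-4,6-dimethoxyphenyl)-7-methoxy-2,3-dihydro-1H-inden-1-ol (racemic) | CCc1cc(OC)cc(OC)c1C1(O)CCc2cccc(OC)c21
F3 | step 2 | 3-(2-ethyl-4,6-dimethoxyphenyl)-4-methoxy-1H-indene | CCc1cc(OC)cc(OC)c1C1=CCc2cccc(OC)c21
F4 | step 2 | 2-[2-(2-ethyl-4,6-dimethoxybenzoyl)-3-methoxyphenyl]acetaldehyde | CCc1cc(OC)cc(OC)c1C(=O)c1c(OC)cccc1CC=O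
F5 | step 4 | 2-[2-(2-ethyl-4,6-dimethoxybenzoyl)-3-methoxyphenyl]acetaldehyde | CCc1cc(OC)cc(OC)c1C(=O)c1c(OC)cccc1CC=O
F6 | step 4 | [(2,2-dimethyl-6-methylidene-6H-1,3-dioxin-4-yl)oxy]trimethylsilane | C=C1C=C(O[Si](C)(C)C)OC(C)(C)O1
F7 | step 4 | 6-{3-[2-(2-ethyl-4,6-dimethoxybenzoyl)-3-methoxyphenyl]-2-hydroxypropyl}-2,2-dimethyl-4H-1,3-dioxin-4-one (racemic) | CCc1cc(OC)cc(OC)c1C(=O)c1c(OC)cccc1CC(O)CC1=CC(=O)OC(C)(C)O1
F8 | step 6 | 2-[2-(2-ethyl-4,6-dihydroxybenzoyl)-3-hydroxyphenyl]acetic acid | CCc1cc(O)cc(O)c1C(=O)c1c(O)cccc1CC(=O)O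
F9 | step 6 | benzyl 2-{2-[2,4-bis(benzyloxy)-6-ethylbenzoyl]-3-(benzyloxy)phenyl}acetate | CCc1cc(OCc2ccccc2)cc(OCc2ccccc2)c1C(=O)c1c(OCc2ccccc2)cccc1CC(=O)OCc1ccccc1
F10 | step 6 | 2-{2-[2,4-bis(benzyloxy)-6-ethylbenzoyl]-3-(benzyloxy)phenyl}acetic acid | CCc1cc(OCc2ccccc2)cc(OCc2ccccc2)c1C(=O)c1c(OCc2ccccc2)cccc1CC(=O)O
F11 | step 6 | 2-{2-[2,4-bis(benzyloxy)-6-ethylbenzoyl]-3-(benzyloxy)phenyl}-1-(1H-imidazol-1-yl)ethan-1-one | CCc1cc(OCc2ccccc2)cc(OCc2ccccc2)c1C(=O)c1c(OCc2ccccc2)cccc1CC(=O)n1ccnc1
F12 | step 6 | 6-(3-{2-[2,4-bis(benzyloxy)-6-ethylbenzoyl]-3-(benzyloxy)phenyl}-2-oxopropyl)-2,2-dimethyl-4H-1,3-dioxin-4-one | CCc1cc(OCc2ccccc2)cc(OCc2ccccc2)c1C(=O)c1c(OCc2ccccc2)cccc1CC(=O)CC1=CC(=O)OC(C)(C)O1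
F13 | step 6 | 6-{2-[2,4-bis(benzyloxy)-6-ethylbenzoyl]-3-(benzyloxy)phenyl}hex-1-ene-1,3,5-trione | CCc1cc(OCc2ccccc2)cc(OCc2ccccc2)c1C(=O)c1c(OCc2ccccc2)cccc1CC(=O)CC(=O)C=C=O
F14 | step 6 | 6-({2-[2,4-bis(benzyloxy)-6-ethylbenzoyl]-3-(benzyloxy)phenyl}methyl)-4-hydroxy-2H-pyran-2-one | CCc1cc(OCc2ccccc2)cc(OCc2ccccc2)c1C(=O)c1c(OCc2ccccc2)cccc1Cc1cc(O)cc(=O)o1
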